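In a one-step world, with E and J simply giving Q, this flask would have stopped where J, the limiting reagent at 0.700 equiv, ran out. I tested that picture against the earlier runs.

| flask | E | J | X | Z | remark | time |
|---|---|---|---|---|---|---|
| Monday's | 0.10 M | 0.70 equiv | 0.040 M | 0.1 mol% | run made earlier |  |
| Saturday's | 0.15 M | 0.70 equiv | 0.040 M | 0.1 mol% | run made earlier |  |
| Wednesday's | 0.20 M | 1 equiv | 0.040 M | 0.1 mol% | run made earlier |  |
| flask | 0.20 M | 0.700 equiv | 0.0400 M | 0.1 mol% |  | 6.0 d |

- Monday's (time / d: Q / %, L / %, E / %): 1.04: 23.8, 7.8, 32.4; 2.08: 34.4, 9.7, 16.0; 3.00: 36.3, 9.9, 14.9; 4.00: 35.3, 9.6, 13.2; 5.00: 35.7, 10.9, 14.1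
- Saturday's (time / d: Q / %, L / %, E / %): 0.417: 9.5, 0.6, 75.0; 0.833: 20.3, 2.5, 54.7; 1.25: 26.7, 3.5, 39.3; 2.50: 32.6, 5.8, 33.8; 5.00: 32.1, 7.4, 34.2
- Wednesday's (time / d: Q / %, L / %, E / %): 0.417: 10.1, 0.6, 80.5; 0.833: 22.3, 0.6, 62.7; 1.25: 29.0, 3.4, 49.5; 2.50: 31.4, 4.2, 41.2; 5.00: 32.8, 4.7, 42.8

(scatter of a reading: 1 percentage point)

- E is a solid; its amount is given per volume of the solution
- at the start none of E is in solution
- L means what is dissolved; the solid is not counted in it

- how much Q there is at 6.0 d, in percent of the E charged
- how much L there is at 6.0 d, in percent of the E charged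
- amount of Q if the flask were left three thousand times as long, in percent of the E charged

Wednesday's run objected at once: Q stopped near 32.8 % with 42.8 % of E still solid, though 1 equiv of J had been charged. At a fixed loading of Z the three plateaus lay close together in percent, so I suspected Z and counted Q per Z charged. That gave 358 for Monday's run, 324 for Saturday's and 321 for Wednesday's.

My first estimate took Saturday's count for this flask too, which put Q near 32.4 %. But Monday's and Saturday's runs had the same equivalents of J, and the count fell between them by 3.4 percentage points of Q, on a scatter of 1 point per reading. I took that fall as real. This flask lies one equal step of cE beyond them, so I continued the line to 289, the turnover number, meaning Q at its plateau per Z charged.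

The next objection was that Wednesday's run, at this same cE, stood higher. It had more J, however, so I read the gap as a power of the equivalents of J, 0.291, and that exponent is rough, since it rests on a line through two plateaus.

I committed to Q at 28.9 %. Wednesday's last two Q readings, 31.4 % and 32.8 %, differ by about the scatter, so I put this flask's Q after the long wait at 28.9 % too. For L I took Wednesday's 4.7 %, read at the same cE with solid present.

The forecast, higher than mine in Q, gave Q 32.4 %, L 4.9 % and, after the long wait, Q 32.6 %, reasoning “so the catalyst has died”.

The flask gave Q 29.0 %, L 5.00 % and, after the long wait, Q 29.0 %.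

    Z + Q → G (k = 6.70 × 10⁻⁴ /M/s)
    L + X → D (k = 0.00860 /M/s)
    E ⇌ L, rate k3*(cs3 - [L]) while solid is left; crystals form when [L] > cs3 (solubility = 10.0 mM, k = 1.30 × 10⁻⁴ /s)
    L + J + Z → Z + Q (k = 15.0 /M²/s)

The flask's Q is a turnover number of 290 against my 289. For the neighbour flask, charged with 0.280 equiv of J, the power gave 222, so Q at 22.2 %. It stood at Q 19.3 %, a turnover number of 193, with Z at 0 % and 31 % of its J still there.

The earlier runs and the new flask were generated by integration from invented constants; scatter was added.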